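Saturday's flask held 25.0 mM of free catalyst against 11 mM of impurity, so I measured its rate against the working catalyst, 14.0 mM: the catalyst charged less the impurity, one for one. Wednesday's flask had 17.0 mM charged and 6.00 mM working.

| setting | Saturday's | Wednesday's | flask |
|---|---|---|---|
| substrate | 0.50 M | 0.50 M | 0.50 M |
| free catalyst | 5 mol% | 3.4 mol% | 5 mol% |
| impurity | 11 mM | 11 mM | 11 mM |
| remark | the very flask that is asked about, followed so far | run made earlier |  |
| time |  |  | 4.0 d |

Saturday's run (percent of the substrate charged)

| time / h | product / % |
|---|---|
| 2.50 | 1.5 |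
| 8.00 | 4.3 |
| 15.0 | 8.7 |
| 20.0 | 11.4 |
| 30.0 | 16.4 |
| 40.0 | 20.7 |
| 50.0 | 24.5 |

Wednesday's run (percent of the substrate charged)

| time / d | product / % |
|---|---|
| 0.333 | 1.1 |
| 0.500 | 2.5 |
| 0.833 | 6.0 |
| 1.04 | 6.6 |
| 1.67 | 9.8 |
| 2.50 | 14.3 |
| 4.00 | 22.1 |

(readings scatter by 0.5 percentage points)

- percentages count the substrate that a species holds: one idle complex counts as two
- what was read earlier has a scatter of 0.5 percentage points, one standard deviation
- on the list of suspects stand: substrate + free catalyst <-> catalyst intermediate A; catalyst intermediate A <-> catalyst intermediate B; catalyst intermediate B -> free catalyst + product; substrate + catalyst intermediate B <-> idle complex; 2 free catalyst -> spent catalyst A; free catalyst + impurity -> spent catalyst B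

* amount of product in percent of the substrate charged, at 10 h, 30 h, 2.5 d and 4.0 d

Saturday's run averaged 0.00570 /h of the charge over its first 20.0 h, and Wednesday's run 0.00230 /h over 4.00 d. Their ratio, 2.48 as read, is larger than the ratio of charges, 1.47, and close to that of working catalyst, 2.33. I therefore read the impurity as taking its share of catalyst first.

Saturday's rate then sagged to 0.00405 /h between 30.0 h and 50.0 h, a factor of 0.711. A rate proportional to substrate would give 0.844; I assigned the remaining 0.842 to dying catalyst. For the end, I let the reciprocal rate keep rising in a straight line, as under second-order loss of catalyst: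

reciprocal rate: 175 h at 10.0 h, 247 h at 40.0 h

at 73.0 h: 326 h

product at 4.0 d: 24.5 % + (4.0 d − 50.0 h) / 326 h = 38.6 %

The forecast gave 5.8 %, 16.3 %, 28.8 % and 40.5 %, saying "That points to second-order catalyst death"; its last value is higher than my 38.6 %.

The flask gave 5.85 %, 16.6 %, 29.2 % and 40.3 %, within the margin of the forecast.

    substrate + free catalyst ⇌ catalyst intermediate A (K = 3.50 /M, k = 3.70 /M/h)
    catalyst intermediate A ⇌ catalyst intermediate B (K = 0.370, k = 1.20 /h)
    catalyst intermediate B → free catalyst + product (k = 2.60 /h)
    substrate + catalyst intermediate B ⇌ idle complex, settled at all times (K = 2.00 /M)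
    2 free catalyst → spent catalyst A (k = 1.90 /M/h)
    free catalyst + impurity → spent catalyst B (k = 1800 /M/h)

Just after the start, free catalyst in Saturday's flask entered catalyst intermediate A at 0.14 of the rate at which it went to spent catalyst B, counting the forward step alone, and by 0.400 d impurity, the limiting reagent of that step, stood at 0 % of its own charge and spent catalyst B at 44.0 % of the catalyst charged. Per working catalyst, Saturday's flask had made 14.4 turnovers at 4.0 d, and Wednesday's run, as read, 18.4 at 4.00 d.

The readings were computed with constants of no real substance, noise included.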